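**Retrosynthetic overview**
1. Target 13 ⇐ opening with water (C–O cleavage) of the cis-fused cyclobutane anhydride 12.
2. 12 ⇐ intramolecular head-to-head [2+2] of the acyclic symmetric anhydride 11. The key disconnection is the acyl–O–acyl C–O bond of 11, which joins two molecules of (E)-acid 10 through a traceless three-atom tether.
3. 10 ⇐ ethyl ester 9 ⇐ vinylogous aldol/elimination of 6-ethylpyranone 5 with ethyl glyoxylate 6.
4. 5 ⇐ O-methylation of 4 ⇐ lactonisation (C–O) of triketo ester 3 ⇐ dianion Claisen of 1 with 2.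
5. Ring order: the pyranone ring first (step 1, carried intact in both halves), the cyclobutane last (step 5).

Assumption: the target as drawn is a meso compound, (1R,2S,3R,4S), with the two CO2H cis, the two pyranonyl groups cis and each pyranonyl trans to the neighbouring CO2H; it has no enantiomer, so the task is to make this one diastereomer.

**Step 1**
Reactants: 1 ethyl 2-methyl-3-oxobutanoate (ethyl 2-methylacetoacetate); 2 ethyl propanoate
Product: 4 6-ethyl-4-hydroxy-3-methyl-2H-pyran-2-one, via triketo ester 3 (not isolated)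
Conditions: 1 (2.0 equiv), LiN(iPr)2 (4.1 equiv), THF, −78→0 °C; 2 (1.0 equiv), 0 °C; aq HCl; crude 3, DBU (1.5 equiv), toluene, 110 °C; aq HCl
Reagents that add atoms: none
Why: γ-Selective Claisen acylation of the β-keto ester dianion gives the 3,5-dioxo ester, whose C5 enol oxygen lactonises onto the ethyl ester under DBU to the 4-hydroxy-2-pyranone; no stereocentre is formed.

**Step 2**
Reactants: 4 6-ethyl-4-hydroxy-3-methyl-2H-pyran-2-one
Product: 5 6-ethyl-4-methoxy-3-methyl-2H-pyran-2-one
Conditions: Me2SO4 (1.2 equiv), K2CO3 (1.5 equiv), acetone, 56 °C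
Reagents that add atoms: dimethyl sulfate, COS(=O)(=O)OC
Why: Williamson-type O-methylation of the acidic vinylogous acid with a hard methylating agent; K2CO3/acetone favours the 4-methoxy-2-pyranone over the 2-methoxy-4-pyranone isomer, which is removed by chromatography.

**Step 3**
Reactants: 5 6-ethyl-4-methoxy-3-methyl-2H-pyran-2-one; 6 ethyl glyoxylate (ethyl 2-oxoacetate)
Product: 9 ethyl (2E)-3-(4-methoxy-3-methyl-2-oxo-2H-pyran-6-yl)but-2-enoate, via aldol adduct 7 (not isolated), via mesylate 8 (not isolated)
Conditions: LiN(iPr)2 (1.1 equiv), THF, −78 °C; 6 (1.5 equiv, freshly distilled), −78 °C; MeSO2Cl (1.5 equiv), −78→0 °C; DBU (3 equiv), 0 °C→rt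
Reagents that add atoms: none
Why: Vinylogous deprotonation at the 6-CH2 gives the extended lithium dienolate, which undergoes aldol addition to the non-enolisable aldehyde; O-mesylation and E1cB elimination through the same dienolate give the conjugated enoate, the (E) isomer (pyranonyl trans to CO2Et) being favoured by allylic strain, and the two aldol stereocentres are erased.

**Step 4**
Reactants: 9 ethyl (2E)-3-(4-methoxy-3-methyl-2-oxo-2H-pyran-6-yl)but-2-enoate
Product: 10 (2E)-3-(4-methoxy-3-methyl-2-oxo-2H-pyran-6-yl)but-2-enoic acid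
Conditions: Me3SnOH (4 equiv), ClCH2CH2Cl, 80 °C; aq HCl (1 M) work-up
Reagents that add atoms: trimethyltin hydroxide, C[Sn](C)(C)O
Why: Tin-mediated acyl substitution delivers hydroxide to the ester carbonyl under near-neutral conditions, sparing the hydroxide-sensitive 4-methoxy-2-pyranone and leaving the (E) alkene untouched.

**Step 5**
Reactants: 10 (2E)-3-(4-methoxy-3-methyl-2-oxo-2H-pyran-6-yl)but-2-enoic acid (two molecules)
Product: 13 (1R,2S,3R,4S)-3,4-bis(4-methoxy-3-methyl-2-oxo-2H-pyran-6-yl)-3,4-dimethylcyclobutane-1,2-dicarboxylic acid (meso; target), via acyclic anhydride 11 (not isolated), via cyclobutane anhydride 12 (not isolated)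
Conditions: iPrN=C=NiPr (0.5 equiv), CH2Cl2, 0 °C→rt, 1 h; dilute to 0.01 M, degas, [Ir(dF(CF3)ppy)2(dtbbpy)]PF6 (1 mol%), 450 nm LEDs, rt; then H2O/THF (1:4), 40 °C
Reagents that add atoms: water, O
Why: Proposed new method: the carbodiimide-formed acyl–O–acyl bond turns two acids into a 1,6-diene with a three-atom tether, so triplet energy transfer to the pyranonyl-enoate triggers 5-exo α–α′ bonding to a bis-tertiary 1,4-diradical that can ring-close only when the new five-membered anhydride is cis-fused, which enforces head-to-head regiochemistry and cis carboxyls, while the larger flat pyranonyl groups take the convex face anti to the anhydride and the methyls the concave face, giving the meso all-cis pattern before neutral water opens the cyclic anhydride without epimerisation; the closest known reaction types are the sensitised intramolecular [2+2] photocycloaddition of cinnamates held on covalent diol templates and of 1,6-dienes that follow the rule of five, not yet shown with an acyclic carboxylic anhydride as a traceless tether or for β-methyl-β-heteroaryl acrylates that form two adjacent quaternary centres.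

**Compound list**
1 | ethyl 2-methyl-3-oxobutanoate | CCOC(=O)C(C)C(C)=O | starting material
2 | ethyl propanoate | CCC(=O)OCC | starting material
3 | ethyl 2-methyl-3,5-dioxoheptanoate (racemic; triketo ester) | CCC(=O)CC(=O)C(C)C(=O)OCC | intermediate
4 | 6-ethyl-4-hydroxy-3-methyl-2H-pyran-2-one | CCc1cc(O)c(C)c(=O)o1 | intermediate
5 | 6-ethyl-4-methoxy-3-methyl-2H-pyran-2-one | CCc1cc(OC)c(C)c(=O)o1 | intermediate
6 | ethyl glyoxylate | CCOC(=O)C=O | starting material
7 | ethyl 2-hydroxy-3-(4-methoxy-3-methyl-2-oxo-2H-pyran-6-yl)butanoate (mixture of diastereomers, formed as its lithium alkoxide) | COc1cc(C(C)C(O)C(=O)OCC)oc(=O)c1C | intermediate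
8 | ethyl 2-(methanesulfonyloxy)-3-(4-methoxy-3-methyl-2-oxo-2H-pyran-6-yl)butanoate (mixture of diastereomers) | COc1cc(C(C)C(OS(C)(=O)=O)C(=O)OCC)oc(=O)c1C | intermediate
9 | ethyl (2E)-3-(4-methoxy-3-methyl-2-oxo-2H-pyran-6-yl)but-2-enoate | COc1cc(/C(C)=C/C(=O)OCC)oc(=O)c1C | intermediate
10 | (2E)-3-(4-methoxy-3-methyl-2-oxo-2H-pyran-6-yl)but-2-enoic acid | COc1cc(/C(C)=C/C(=O)O)oc(=O)c1C | intermediate
11 | (2E)-3-(4-methoxy-3-methyl-2-oxo-2H-pyran-6-yl)but-2-enoic anhydride (symmetric, E,E) | COc1cc(/C(C)=C/C(=O)OC(=O)/C=C(C)/c2cc(OC)c(C)c(=O)o2)oc(=O)c1C | intermediate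
12 | (1R,5S,6R,7S)-6,7-bis(4-methoxy-3-methyl-2-oxo-2H-pyran-6-yl)-6,7-dimethyl-3-oxabicyclo[3.2.0]heptane-2,4-dione (meso; cis-fused; both pyranonyl groups anti to the anhydride ring, both methyls syn to it) | COc1cc([C@@]2(C)[C@@H]3C(=O)OC(=O)[C@@H]3[C@@]2(C)c2cc(OC)c(C)c(=O)o2)oc(=O)c1C | intermediate
13 | (1R,2S,3R,4S)-3,4-bis(4-methoxy-3-methyl-2-oxo-2H-pyran-6-yl)-3,4-dimethylcyclobutane-1,2-dicarboxylic acid (meso) | COc1cc([C@@]2(C)[C@H](C(=O)O)[C@H](C(=O)O)[C@@]2(C)c2cc(OC)c(C)c(=O)o2)oc(=O)c1C | target

**Total step count:** 5. **Longest linear sequence:** 5 steps (1 → 4 → 5 → 9 → 10 → 13).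

**Three steps most likely to fail**

Step 5 (the proposed new step). The diradical may close with one pyranonyl group on the concave face, giving a diastereomer; part of the in-situ anhydride may be lost as N-acylurea; and the product pyranones could be sensitised slowly on over-irradiation. The fallback uses known chemistry, sets out from 10 and comes back at 13. Two molecules of 10 are esterified onto naphthalene-1,8-diol (dicyclohexylcarbodiimide, DMAP, CH2Cl2) to give naphthalene-1,8-diyl bis[(2E)-3-(4-methoxy-3-methyl-2-oxo-2H-pyran-6-yl)but-2-enoate] F1. The peri-diol holds the two enoates face to face, and irradiation of the crystalline film at 365 nm gives the head-to-head, all-cis cyclobutane as the cyclic diester naphthalene-1,8-diyl (1R,2S,3R,4S)-3,4-bis(4-methoxy-3-methyl-2-oxo-2H-pyran-6-yl)-3,4-dimethylcyclobutane-1,2-dicarboxylate F2, as in the established diol-template route to β-truxinic acids. LiOH/H2O2 (THF/H2O, 0 °C) then cleaves the two aryl esters, which react far faster than the pyranone lactone, to give 13 and return the diol.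

Step 3. Partly polymerised ethyl glyoxylate can give poor aldol conversion, and the elimination can give E/Z mixtures or the deconjugated β,γ-isomer. The fallback sets out from 5 and comes back at 9. Riley oxidation of the activated 6-CH2 group with SeO2 (1,4-dioxane, 100 °C) gives 6-acetyl-4-methoxy-3-methyl-2H-pyran-2-one F3. Horner–Wadsworth–Emmons olefination with triethyl phosphonoacetate (NaH, THF, 0 °C→rt) then gives 9, with the (E) isomer predominating and separable from the (Z) isomer by chromatography.

Step 4. The β,β-disubstituted conjugated ethyl ester may hydrolyse slowly, and forcing conditions could open the pyranone or remove the 4-methoxy group. The fallback sets out from 5 and comes back at 10. Step 3 is run with tert-butyl glyoxylate in place of 6, giving tert-butyl 2-hydroxy-3-(4-methoxy-3-methyl-2-oxo-2H-pyran-6-yl)butanoate F4, then its mesylate tert-butyl 2-(methanesulfonyloxy)-3-(4-methoxy-3-methyl-2-oxo-2H-pyran-6-yl)butanoate F5 and, after DBU elimination, tert-butyl (2E)-3-(4-methoxy-3-methyl-2-oxo-2H-pyran-6-yl)but-2-enoate F6. CF3CO2H in CH2Cl2 at rt then removes the tert-butyl group by acidolysis, with no nucleophile present, to give 10.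

**Further compounds**
F1 | step 5 | naphthalene-1,8-diyl bis[(2E)-3-(4-methoxy-3-methyl-2-oxo-2H-pyran-6-yl)but-2-enoate] | COc1cc(/C(C)=C/C(=O)Oc2cccc3cccc(OC(=O)/C=C(C)/c4cc(OC)c(C)c(=O)o4)c23)oc(=O)c1C
F2 | step 5 | naphthalene-1,8-diyl (1R,2S,3R,4S)-3,4-bis(4-methoxy-3-methyl-2-oxo-2H-pyran-6-yl)-3,4-dimethylcyclobutane-1,2-dicarboxylate (cyclic diester) | COc1cc([C@@]2(C)[C@@H]3C(=O)Oc4cccc5cccc(OC(=O)[C@@H]3[C@@]2(C)c2cc(OC)c(C)c(=O)o2)c45)oc(=O)c1C
F3 | step 3 | 6-acetyl-4-methoxy-3-methyl-2H-pyran-2-one | CC(=O)c1cc(OC)c(C)c(=O)o1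
F4 | step 4 | tert-butyl 2-hydroxy-3-(4-methoxy-3-methyl-2-oxo-2H-pyran-6-yl)butanoate (mixture of diastereomers) | COc1cc(C(C)C(O)C(=O)OC(C)(C)C)oc(=O)c1C
F5 | step 4 | tert-butyl 2-(methanesulfonyloxy)-3-(4-methoxy-3-methyl-2-oxo-2H-pyran-6-yl)butanoate (mixture of diastereomers) | COc1cc(C(C)C(OS(C)(=O)=O)C(=O)OC(C)(C)C)oc(=O)c1C
F6 | step 4 | tert-butyl (2E)-3-(4-methoxy-3-methyl-2-oxo-2H-pyran-6-yl)but-2-enoate | COc1cc(/C(C)=C/C(=O)OC(C)(C)C)oc(=O)c1C
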